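- The tetronic acid ring is made last, by Dieckmann cyclisation of the O-propanoyl derivative of an (R)-α-hydroxy ester that already carries the whole side chain.
- The triene is cut at the sp2–sp2 bond between the Z-trisubstituted alkene and the E,E-diene: Suzuki–Miyaura coupling of an eastern (Z)-alkenylboronate with a western (E,E)-dienyl iodide.
- Eastern piece (new step): a catalytic enantioselective allylboration of a glyoxylate with a 2-methylallyl gem-diboronate forms the C5–CH2 bond, the (R) centre and the Z-alkenylboronate in one operation.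
- Western piece: E-selective Wittig and Takai olefinations on a 3-(furyl)propanal; its 2,4-disubstituted furan comes from a commercial 4-bromo-2-formylfuran by Negishi coupling, 3-furyllithium addition and ionic deoxygenation.
- Ring order: both furan rings are bought intact; the only ring formed is the tetronic acid, in the final step.

Assumption: the (R)-phosphoric acid of step 8 is taken to direct Re-face addition to the glyoxylate aldehyde (its usual sense with aldehydes), which gives 2R; were the sense reversed, the (S)-acid would be used with nothing else changed.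

Step 1
Reactants: 1 4-bromofuran-2-carbaldehyde; 2 (3-ethoxy-3-oxopropyl)zinc bromide (commercial THF solution)
Product: 3 ethyl 3-(5-formylfuran-3-yl)propanoate
Conditions: Pd(OAc)2 (2 mol%), 2-dicyclohexylphosphino-2′,6′-dimethoxybiphenyl (4 mol%), THF, 25 °C
Reagents that add atoms: none
Why: Negishi cross-coupling, in which the formyl-activated C–Br bond adds readily to zerovalent palladium and the alkylzinc bromide tolerates both the free aldehyde and its own ester.

Step 2
Reactants: 4 3-bromofuran; 3 ethyl 3-(5-formylfuran-3-yl)propanoate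
Product: 6 racemic ethyl 3-{5-[furan-3-yl(hydroxy)methyl]furan-3-yl}propanoate, via furan-3-yllithium 5 (not isolated)
Conditions: 4, n-BuLi (1.05 equiv), THF, −78 °C, 20 min; then 3, −78 °C, 1 h; H2O
Reagents that add atoms: none
Why: Bromine–lithium exchange gives 3-furyllithium, which at −78 °C undergoes 1,2-addition to the aldehyde far faster than to the ethyl ester; the carbinol centre is racemic and is removed in step 3.

Step 3
Reactants: 6 racemic ethyl 3-{5-[furan-3-yl(hydroxy)methyl]furan-3-yl}propanoate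
Product: 7 ethyl 3-[5-(furan-3-ylmethyl)furan-3-yl]propanoate
Conditions: Et3SiH (3 equiv), CF3CO2H (3 equiv), CH2Cl2, −40 → −10 °C
Reagents that add atoms: none
Why: Ionic hydrogenation (deoxygenation), in which acid ionises the doubly furyl-stabilised carbinol and Et3SiH traps the cation as the diarylmethane while the ester is untouched.

Step 4
Reactants: 7 ethyl 3-[5-(furan-3-ylmethyl)furan-3-yl]propanoate
Product: 8 3-[5-(furan-3-ylmethyl)furan-3-yl]propanal
Conditions: i-Bu2AlH (1.05 equiv), CH2Cl2, −78 °C; MeOH, then aq. KNaC4H4O6 (potassium sodium tartrate)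
Reagents that add atoms: none
Why: Partial ester reduction with i-Bu2AlH, whose tetrahedral aluminium hemiacetal is stable at −78 °C and collapses to the aldehyde only on work-up.

Step 5
Reactants: 8 3-[5-(furan-3-ylmethyl)furan-3-yl]propanal; 9 2-(triphenylphosphoranylidene)propanal
Product: 10 (2E)-5-[5-(furan-3-ylmethyl)furan-3-yl]-2-methylpent-2-enal
Conditions: 9 (1.3 equiv), toluene, 90 °C
Reagents that add atoms: none
Why: Wittig olefination with a stabilised ylide, which gives the (E)-2-methyl-2-enal with high selectivity and sets the E-trisubstituted alkene of the target.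

Step 6
Reactants: 10 (2E)-5-[5-(furan-3-ylmethyl)furan-3-yl]-2-methylpent-2-enal
Product: 11 2-(furan-3-ylmethyl)-4-[(3E,5E)-6-iodo-4-methylhexa-3,5-dien-1-yl]furan
Conditions: CrCl2 (6 equiv), CHI3 (2 equiv), THF/1,4-dioxane 1:6, 0 → 25 °C, dark
Reagents that add atoms: iodoform (IC(I)I)
Why: Takai olefination, in which the geminal dichromium reagent from CHI3 and CrCl2 adds to the aldehyde and eliminates to the (E)-iodoalkene without disturbing the existing E-alkene or the furans.

Step 7
Reactants: 12 2,2′-methylenebis(4,4,5,5-tetramethyl-1,3,2-dioxaborolane); 13 2-bromopropene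
Product: 16 2,2′-(2-methylprop-2-ene-1,1-diyl)bis(4,4,5,5-tetramethyl-1,3,2-dioxaborolane), via lithiated diborylmethane 14 (not isolated), via diborylmethylzinc bromide 15 (not isolated)
Conditions: lithium 2,2,6,6-tetramethylpiperidide (1.05 equiv), THF, 0 °C; ZnBr2 (1.1 equiv), 0 → 25 °C; then 13, Pd[P(t-Bu)3]2 (3 mol%), 25 → 45 °C
Reagents that add atoms: none
Why: Deprotonation between two boron atoms, transmetalation to zinc and Negishi coupling with the alkenyl bromide, where without added base the C–B bonds stay out of the palladium cycle.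

Step 8
Reactants: 16 2,2′-(2-methylprop-2-ene-1,1-diyl)bis(4,4,5,5-tetramethyl-1,3,2-dioxaborolane); 17 ethyl glyoxylate (freshly distilled, 1.5 equiv)
Product: 19 ethyl (2R,4Z)-2-hydroxy-4-methyl-5-(4,4,5,5-tetramethyl-1,3,2-dioxaborolan-2-yl)pent-4-enoate, via O-boryl allylation adduct 18 (not isolated)
Conditions: (R)-3,3′-bis(2,4,6-triisopropylphenyl)-1,1′-binaphthyl-2,2′-diyl hydrogen phosphate (5 mol%), 4 Å molecular sieves, toluene, −60 °C, 48 h; then aq. NaHCO3, 0 °C
Reagents that add atoms: none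
Why: Proposed new method: a chiral phosphoric acid-catalysed allylboration of a glyoxylate with a 2-methyl-substituted allylic gem-diboronate, a reagent–electrophile pairing not yet demonstrated, in which the acid hydrogen-bonds the formyl C–H and a boronate oxygen of the reacting boron in a closed chair transition state so that the CH2 terminus adds to the Re face (2R), while the spectator boryl group sits pseudo-axial because a pseudo-equatorial one would eclipse the 2-methyl group (allylic 1,2-strain) and meet the catalyst aryl groups, which delivers the Z-alkenylboronate; the closest known reaction type is the chiral phosphoric acid-catalysed allylboration of aldehydes with α-boryl allyl- and crotylboronates to (Z)-δ-boryl homoallylic alcohols.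

Step 9
Reactants: 19 ethyl (2R,4Z)-2-hydroxy-4-methyl-5-(4,4,5,5-tetramethyl-1,3,2-dioxaborolan-2-yl)pent-4-enoate; 11 2-(furan-3-ylmethyl)-4-[(3E,5E)-6-iodo-4-methylhexa-3,5-dien-1-yl]furan
Product: 20 ethyl (2R,4Z,6E,8E)-11-[5-(furan-3-ylmethyl)furan-3-yl]-2-hydroxy-4,8-dimethylundeca-4,6,8-trienoate
Conditions: PdCl2(dppf)·CH2Cl2 (5 mol%; dppf = 1,1′-bis(diphenylphosphino)ferrocene), K3PO4 (3 equiv), degassed THF/H2O 5:1, 25 °C, dark
Reagents that add atoms: none
Why: Suzuki–Miyaura coupling of an alkenylboronate with an alkenyl iodide proceeds with retention at both partners, giving the 4Z,6E,8E triene, and the mild phosphate base spares the hydroxy ester and its C2 centre.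

Step 10
Reactants: 20 ethyl (2R,4Z,6E,8E)-11-[5-(furan-3-ylmethyl)furan-3-yl]-2-hydroxy-4,8-dimethylundeca-4,6,8-trienoate
Product: 21 ethyl (2R,4Z,6E,8E)-11-[5-(furan-3-ylmethyl)furan-3-yl]-4,8-dimethyl-2-(propanoyloxy)undeca-4,6,8-trienoate
Conditions: (EtCO)2O (1.5 equiv), Et3N (2 equiv), 4-(dimethylamino)pyridine (5 mol%), CH2Cl2, 0 °C
Reagents that add atoms: propanoic anhydride (CCC(=O)OC(=O)CC)
Why: Nucleophile-catalysed O-acylation (esterification) of the secondary alcohol, which leaves the stereocentre and the triene untouched.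

Step 11
Reactants: 21 ethyl (2R,4Z,6E,8E)-11-[5-(furan-3-ylmethyl)furan-3-yl]-4,8-dimethyl-2-(propanoyloxy)undeca-4,6,8-trienoate
Product: 23 (5R)-5-{(2Z,4E,6E)-9-[5-(furan-3-ylmethyl)furan-3-yl]-2,6-dimethylnona-2,4,6-trien-1-yl}-4-hydroxy-3-methylfuran-2(5H)-one, via propanoate lithium enolate 22 (not isolated)
Conditions: LiN(SiMe3)2 (2.5 equiv), THF, −78 → −20 °C; then 1 M HCl (aq) to pH 3, 0 °C
Reagents that add atoms: none
Why: Dieckmann (intramolecular Claisen) condensation, in which the propanoate enolate attacks the neighbouring ethyl ester in a 5-exo closure and the product is held as the tetronate anion, so the C5 centre set in step 8 is carried through unchanged.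

Compound list
1 | 4-bromofuran-2-carbaldehyde | O=Cc1cc(Br)co1 | starting material
2 | (3-ethoxy-3-oxopropyl)zinc bromide | CCOC(=O)CC[Zn]Br | starting material
3 | ethyl 3-(5-formylfuran-3-yl)propanoate | CCOC(=O)CCc1coc(C=O)c1 | intermediate
4 | 3-bromofuran | Brc1ccoc1 | starting material
5 | furan-3-yllithium | [Li]c1ccoc1 | intermediate
6 | ethyl 3-{5-[furan-3-yl(hydroxy)methyl]furan-3-yl}propanoate, racemic at the carbinol carbon | CCOC(=O)CCc1coc(C(O)c2ccoc2)c1 | intermediate
7 | ethyl 3-[5-(furan-3-ylmethyl)furan-3-yl]propanoate | CCOC(=O)CCc1coc(Cc2ccoc2)c1 | intermediate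
8 | 3-[5-(furan-3-ylmethyl)furan-3-yl]propanal | O=CCCc1coc(Cc2ccoc2)c1 | intermediate
9 | 2-(triphenylphosphoranylidene)propanal | CC(C=O)=P(c1ccccc1)(c1ccccc1)c1ccccc1 | starting material
10 | (2E)-5-[5-(furan-3-ylmethyl)furan-3-yl]-2-methylpent-2-enal | O=C/C(C)=C/CCc1coc(Cc2ccoc2)c1 | intermediate
11 | 2-(furan-3-ylmethyl)-4-[(3E,5E)-6-iodo-4-methylhexa-3,5-dien-1-yl]furan | I/C=C/C(C)=C/CCc1coc(Cc2ccoc2)c1 | intermediate
12 | 2,2′-methylenebis(4,4,5,5-tetramethyl-1,3,2-dioxaborolane) | CC1(C)OB(CB2OC(C)(C)C(C)(C)O2)OC1(C)C | starting material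
13 | 2-bromopropene | CC(Br)=C | starting material
14 | [bis(4,4,5,5-tetramethyl-1,3,2-dioxaborolan-2-yl)methyl]lithium | [Li]C(B1OC(C)(C)C(C)(C)O1)B1OC(C)(C)C(C)(C)O1 | intermediate
15 | [bis(4,4,5,5-tetramethyl-1,3,2-dioxaborolan-2-yl)methyl]zinc bromide | Br[Zn]C(B1OC(C)(C)C(C)(C)O1)B1OC(C)(C)C(C)(C)O1 | intermediate
16 | 2,2′-(2-methylprop-2-ene-1,1-diyl)bis(4,4,5,5-tetramethyl-1,3,2-dioxaborolane) | C=C(C)C(B1OC(C)(C)C(C)(C)O1)B1OC(C)(C)C(C)(C)O1 | intermediate
17 | ethyl glyoxylate (ethyl 2-oxoacetate) | CCOC(=O)C=O | starting material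
18 | ethyl (2R,4Z)-4-methyl-5-(4,4,5,5-tetramethyl-1,3,2-dioxaborolan-2-yl)-2-[(4,4,5,5-tetramethyl-1,3,2-dioxaborolan-2-yl)oxy]pent-4-enoate | CCOC(=O)[C@H](OB1OC(C)(C)C(C)(C)O1)C/C(C)=C\B1OC(C)(C)C(C)(C)O1 | intermediate
19 | ethyl (2R,4Z)-2-hydroxy-4-methyl-5-(4,4,5,5-tetramethyl-1,3,2-dioxaborolan-2-yl)pent-4-enoate | CCOC(=O)[C@H](O)C/C(C)=C\B1OC(C)(C)C(C)(C)O1 | intermediate
20 | ethyl (2R,4Z,6E,8E)-11-[5-(furan-3-ylmethyl)furan-3-yl]-2-hydroxy-4,8-dimethylundeca-4,6,8-trienoate | CCOC(=O)[C@H](O)C\C(C)=C/C=C/C(C)=C/CCc1coc(Cc2ccoc2)c1 | intermediate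
21 | ethyl (2R,4Z,6E,8E)-11-[5-(furan-3-ylmethyl)furan-3-yl]-4,8-dimethyl-2-(propanoyloxy)undeca-4,6,8-trienoate | CCOC(=O)[C@H](OC(=O)CC)C\C(C)=C/C=C/C(C)=C/CCc1coc(Cc2ccoc2)c1 | intermediate
22 | ethyl (2R,4Z,6E,8E)-11-[5-(furan-3-ylmethyl)furan-3-yl]-2-{[1-(lithiooxy)prop-1-en-1-yl]oxy}-4,8-dimethylundeca-4,6,8-trienoate | CCOC(=O)[C@H](OC(O[Li])=CC)C\C(C)=C/C=C/C(C)=C/CCc1coc(Cc2ccoc2)c1 | intermediate
23 | (5R)-5-{(2Z,4E,6E)-9-[5-(furan-3-ylmethyl)furan-3-yl]-2,6-dimethylnona-2,4,6-trien-1-yl}-4-hydroxy-3-methylfuran-2(5H)-one | CC1=C(O)[C@@H](C\C(C)=C/C=C/C(C)=C/CCc2coc(Cc3ccoc3)c2)OC1=O | target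

Total step count: 11. Longest linear sequence: 9 steps (steps 1–6, then 9, 10 and 11, from 4-bromofuran-2-carbaldehyde).

Steps most likely to fail

Step 8 (the proposed new allylboration). The glyoxylate is electrophilic enough that an uncatalysed background addition could erode the ee. The Z/E ratio also rests on the pseudo-axial preference of the spectator boryl group, and the hindered gem-diboronate may react slowly at −60 °C. Fallback with known chemistry, setting out from 17 and coming back at 20: 17 and 2-methylpropene undergo the titanium-catalysed asymmetric glyoxylate–ene reaction [(R)-1,1′-bi-2-naphthol, TiCl2(Oi-Pr)2, 4 Å molecular sieves, CH2Cl2, −30 °C] to give ethyl (2R)-2-hydroxy-4-methylpent-4-enoate F1. Silylation with chloro(dimethyl)vinylsilane and Et3N gives ethyl (2R)-2-{[ethenyl(dimethyl)silyl]oxy}-4-methylpent-4-enoate F2. Ring-closing metathesis with Mo(=CHCMe2Ph)(=NC6H3-2,6-i-Pr2)[OCMe(CF3)2]2 in benzene closes the six-membered siloxane ethyl (6R)-2,2,4-trimethyl-5,6-dihydro-2H-1,2-oxasiline-6-carboxylate F3, whose ring forces silicon cis to the CH2 group. Fluoride-promoted palladium cross-coupling of F3 with iodide 11 (Pd(dba)2, Bu4NF, THF, 25 °C) then gives 20 with the same Z geometry and the free hydroxyl, and the route continues at step 10.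

Step 3 (ionic deoxygenation). The furfuryl-type cation can alkylate another furan ring (oligomers) and excess acid/silane can reduce furans. Fallback that avoids any cation, setting out from 3 and coming back at 7: NaBH4 (EtOH, 0 °C) reduces the aldehyde of 3 to ethyl 3-[5-(hydroxymethyl)furan-3-yl]propanoate F4. ClP(O)(OEt)2 and pyridine convert it into ethyl 3-(5-{[(diethoxyphosphoryl)oxy]methyl}furan-3-yl)propanoate F5. An sp3–sp2 Suzuki–Miyaura coupling of F5 with commercial furan-3-ylboronic acid (Pd(OAc)2, PPh3, K3PO4, toluene, 80 °C) forms the diarylmethane 7 directly.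

Step 11 (Dieckmann closure). The base can also deprotonate C2 of the α-acyloxy ester, leading to epimerisation or 1,2-acyl migration. Fallback that reverses the order of bond formation (C–C bond first, lactone second), setting out from 20 and coming back at 23: t-BuMe2SiOSO2CF3 and 2,6-lutidine give ethyl (2R,4Z,6E,8E)-2-{[tert-butyl(dimethyl)silyl]oxy}-11-[5-(furan-3-ylmethyl)furan-3-yl]-4,8-dimethylundeca-4,6,8-trienoate F6. Crossed Claisen condensation with the lithium enolate of methyl propanoate (3 equiv, from LiN(i-Pr)2, THF, −78 → −30 °C) gives methyl (4R,6Z,8E,10E)-4-{[tert-butyl(dimethyl)silyl]oxy}-13-[5-(furan-3-ylmethyl)furan-3-yl]-2,6,10-trimethyl-3-oxotrideca-6,8,10-trienoate F7 as both C2 epimers. Bu4NF (THF, 0 °C) removes the silyl group and the freed hydroxyl lactonises onto the methyl ester, giving 23 after mild acidification.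

Further compounds
F1 | step 8 | ethyl (2R)-2-hydroxy-4-methylpent-4-enoate | CCOC(=O)[C@H](O)CC(C)=C
F2 | step 8 | ethyl (2R)-2-{[ethenyl(dimethyl)silyl]oxy}-4-methylpent-4-enoate | CCOC(=O)[C@H](O[Si](C)(C)C=C)CC(C)=C
F3 | step 8 | ethyl (6R)-2,2,4-trimethyl-5,6-dihydro-2H-1,2-oxasiline-6-carboxylate | CCOC(=O)[C@H]1CC(C)=C[Si](C)(C)O1
F4 | step 3 | ethyl 3-[5-(hydroxymethyl)furan-3-yl]propanoate | CCOC(=O)CCc1coc(CO)c1
F5 | step 3 | ethyl 3-(5-{[(diethoxyphosphoryl)oxy]methyl}furan-3-yl)propanoate | CCOC(=O)CCc1coc(COP(=O)(OCC)OCC)c1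
F6 | step 11 | ethyl (2R,4Z,6E,8E)-2-{[tert-butyl(dimethyl)silyl]oxy}-11-[5-(furan-3-ylmethyl)furan-3-yl]-4,8-dimethylundeca-4,6,8-trienoate | CCOC(=O)[C@H](O[Si](C)(C)C(C)(C)C)C\C(C)=C/C=C/C(C)=C/CCc1coc(Cc2ccoc2)c1
F7 | step 11 | methyl (4R,6Z,8E,10E)-4-{[tert-butyl(dimethyl)silyl]oxy}-13-[5-(furan-3-ylmethyl)furan-3-yl]-2,6,10-trimethyl-3-oxotrideca-6,8,10-trienoate (both C2 epimers) | COC(=O)C(C)C(=O)[C@H](O[Si](C)(C)C(C)(C)C)C\C(C)=C/C=C/C(C)=C/CCc1coc(Cc2ccoc2)c1
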